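**Retrosynthetic overview**

1. Ring C is opened last at O1–C2 and C2–C3, which leaves a one-carbon unit (a formamide acetal) and a 2-hydroxydeoxybenzoin; ring B is bought as 2,3,4-trimethoxyphenylacetic acid.
2. The strategy rests on ring A: the C6 methoxy is para to the oxygen on C8a, the C4 carbonyl hangs on C4a ortho to that oxygen, C7 carries the second methoxy, and C5 and C8 carry hydrogen. This is an ortho-acyl 4-methoxyphenol, the pattern a Dötz benzannulation delivers.
3. Ring A is cut at C5–C6, C4a–C8a and C8–C8a into a methoxy(1-methoxyvinyl)carbene complex of zerovalent chromium (C6, C7, C8), one of its CO ligands (C8a) and a terminal ynone (C4a, C5, with C4, the C3 methylene and ring B attached).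
4. The carbene complex comes from methyl vinyl ether, Cr(CO)6 and Me3OBF4; the ynone comes from the arylacetic acid through its Weinreb amide and ethynylmagnesium bromide.
5. Ring order: ring B purchased, ring A by benzannulation, ring C by aminomethylenation and cyclisation.

Key step: step 4

Remark: the target has no stereocentre, so no step has to set configuration; 2,3,4-trimethoxyphenylacetic acid and ethynylmagnesium bromide (THF solution) are taken as purchasable.

**Route**

Step 1
Reactants: 1 methyl vinyl ether; 2 chromium hexacarbonyl Cr(CO)6
Product: 5 pentacarbonyl[methoxy(1-methoxyethenyl)carbene]chromium, via 1-methoxyvinyllithium 3 (not isolated), via lithium pentacarbonyl(2-methoxyacryloyl)chromate 4 (not isolated)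
Conditions: 1 (excess), t-BuLi, THF, −78 to 0 °C; add to 2, Et2O, 0 °C to rt; evaporate; Me3OBF4, CH2Cl2, 0 °C; quick filtration through silica under Ar
Reagents that add atoms: trimethyloxonium tetrafluoroborate, C[O+](C)C.F[B-](F)(F)F
Why: Fischer carbene synthesis, in which α-lithiation of the vinyl ether gives an acyl-anion equivalent that adds to a CO ligand of Cr(CO)6 and the hard oxonium salt then methylates the acylate at oxygen.

Step 2
Reactants: 6 2,3,4-trimethoxyphenylacetic acid
Product: 8 N-methoxy-N-methyl-2-(2,3,4-trimethoxyphenyl)acetamide, via acyl imidazole 7 (not isolated)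
Conditions: 1,1'-carbonyldiimidazole, CH2Cl2, rt; then MeNHOMe·HCl, rt
Reagents that add atoms: N,O-dimethylhydroxylamine hydrochloride, CNOC.Cl
Why: Weinreb amide formation through the acyl imidazole, a standard acyl substitution that needs no acid chloride and leaves the aryl methyl ethers untouched.

Step 3
Reactants: 8 N-methoxy-N-methyl-2-(2,3,4-trimethoxyphenyl)acetamide; 9 ethynylmagnesium bromide
Product: 11 1-(2,3,4-trimethoxyphenyl)but-3-yn-2-one, via bromomagnesium N-methoxy-N-methylhemiaminal chelate 10 (not isolated)
Conditions: THF, −20 to 0 °C; inverse quench into cold 1 M aq. NaHSO4; short silica plug, used at once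
Reagents that add atoms: none
Why: Weinreb ketone synthesis, in which the five-membered magnesium chelate holds the tetrahedral adduct until work-up so that only one alkynyl group adds, and the inverse acidic quench keeps the released amine protonated and away from the ynone.

Step 4
Reactants: 5 pentacarbonyl[methoxy(1-methoxyethenyl)carbene]chromium; 11 1-(2,3,4-trimethoxyphenyl)but-3-yn-2-one
Product: 13 1-(2-hydroxy-4,5-dimethoxyphenyl)-2-(2,3,4-trimethoxyphenyl)ethanone, via tricarbonylchromium phenol complex 12 (not isolated)
Conditions: THF (0.05 M in 5), 50 °C, Ar, 11 (1.5 equiv) added slowly; then air, daylight, Et2O, rt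
Reagents that add atoms: none
Why: Dötz benzannulation: loss of one CO from 5 lets the alkyne bind and insert into the chromium–carbene bond, CO insertion turns the resulting vinylcarbene into a chromium-bound dienylketene, and tautomerisation after ring closure gives the phenol as its Cr(CO)3 complex 12, which air and light strip of the metal. Ring A closes by 6π electrocyclisation of the dienylketene, the ketene carbon (C8a) bonding to the vinyl CH2 carbon (C8), after C5–C6 and C4a–C8a have been made by the two insertions. The closest known reactions are benzannulations of alkenyl(methoxy)carbene complexes of zerovalent chromium, 1-alkoxyalkenyl ones such as the dihydropyranyl complex included, with terminal alkynes, among them alkynes conjugated to a carbonyl group. No stereocentre is formed. The step needs the alkyne to insert with its CH terminus on the carbene carbon, so that the acyl-bearing carbon ends next to the CO-derived carbon and the ketone stands ortho to the new hydroxyl; the steric bias of a terminal alkyne should secure this, and chromium, the alkoxy carbene and THF favour the six-membered phenol over five-membered ring products. Slow addition keeps the enolisable ynone dilute so that insertion outruns its oligomerisation.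

Step 5
Reactants: 13 1-(2-hydroxy-4,5-dimethoxyphenyl)-2-(2,3,4-trimethoxyphenyl)ethanone
Product: 15 6,7,2',3',4'-pentamethoxyisoflavone, via enaminone 14 (not isolated)
Conditions: Me2NCH(OMe)2 (3 equiv), toluene, 100 °C; then AcOH, 60 °C
Reagents that add atoms: N,N-dimethylformamide dimethyl acetal, COC(OC)N(C)C
Why: Aminomethylenation of the doubly activated methylene by the formamide acetal followed by intramolecular addition–elimination of the ortho phenol with loss of dimethylamine, the standard deoxybenzoin route to isoflavones.

**Compound list**

1 | methyl vinyl ether | COC=C | starting material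
2 | chromium hexacarbonyl, Cr(CO)6 | O=C=[Cr](=C=O)(=C=O)(=C=O)(=C=O)=C=O | starting material
3 | 1-methoxyvinyllithium | [Li]C(=C)OC | intermediate (not isolated)
4 | lithium pentacarbonyl(2-methoxyacryloyl)chromate | COC(=C)C([O-])=[Cr](=C=O)(=C=O)(=C=O)(=C=O)=C=O.[Li+] | intermediate (not isolated)
5 | pentacarbonyl[methoxy(1-methoxyethenyl)carbene]chromium | COC(=C)C(OC)=[Cr](=C=O)(=C=O)(=C=O)(=C=O)=C=O | intermediate
6 | 2,3,4-trimethoxyphenylacetic acid | COc1ccc(CC(O)=O)c(OC)c1OC | starting material
7 | 1-[(2,3,4-trimethoxyphenyl)acetyl]imidazole | COc1ccc(CC(=O)n2ccnc2)c(OC)c1OC | intermediate (not isolated)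
8 | N-methoxy-N-methyl-2-(2,3,4-trimethoxyphenyl)acetamide | COc1ccc(CC(=O)N(C)OC)c(OC)c1OC | intermediate
9 | ethynylmagnesium bromide | C#C[Mg]Br | starting material
10 | bromomagnesium alkoxide of 2-[methoxy(methyl)amino]-1-(2,3,4-trimethoxyphenyl)but-3-yn-2-ol (racemic tetrahedral adduct, chelated) | C#CC(O[Mg]Br)(Cc1ccc(OC)c(OC)c1OC)N(C)OC | intermediate (not isolated)
11 | 1-(2,3,4-trimethoxyphenyl)but-3-yn-2-one | C#CC(=O)Cc1ccc(OC)c(OC)c1OC | intermediate
12 | tricarbonyl[η6-1-(2-hydroxy-4,5-dimethoxyphenyl)-2-(2,3,4-trimethoxyphenyl)ethanone]chromium, Cr(CO)3 on ring A (arene and Cr(CO)3 fragment written as two components) | COc1cc(O)c(cc1OC)C(=O)Cc1ccc(OC)c(OC)c1OC.O=C=[Cr](=C=O)=C=O | intermediate (not isolated)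
13 | 1-(2-hydroxy-4,5-dimethoxyphenyl)-2-(2,3,4-trimethoxyphenyl)ethanone | COc1cc(O)c(cc1OC)C(=O)Cc1ccc(OC)c(OC)c1OC | intermediate
14 | (E)-3-(dimethylamino)-1-(2-hydroxy-4,5-dimethoxyphenyl)-2-(2,3,4-trimethoxyphenyl)prop-2-en-1-one (geometry of no consequence for the ring closure) | COc1cc(O)c(cc1OC)C(=O)/C(=C/N(C)C)c1ccc(OC)c(OC)c1OC | intermediate (not isolated)
15 | 6,7,2',3',4'-pentamethoxyisoflavone | COc1cc2occ(-c3ccc(OC)c(OC)c3OC)c(=O)c2cc1OC | target

**Step count**

Total: 5 steps. Longest linear sequence: 4 steps (6 to 8 to 11 to 13 to 15; steps 2, 3, 4, 5).

**Steps most likely to fail**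

Step 4. The electron-poor, enolisable ynone may oligomerise or take up nucleophiles faster than it inserts. The conjugated carbonyl may also erode the steric bias of insertion, so that the acyl-bearing carbon ends next to the carbene carbon and the phenol formed cannot close ring C. The electron-rich carbene complex may decompose thermally before CO loss becomes productive. The fallback gives up the annulation and builds the same ketone on a preformed ring A. It sets out from acid 6, which is heated with commercial 3,4-dimethoxyphenol in BF3·OEt2 at 80–90 °C. The acid first esterifies the phenol to 3,4-dimethoxyphenyl (2,3,4-trimethoxyphenyl)acetate F1. F1 should undergo Fries rearrangement in the same flask to the position ortho to the hydroxyl and para to the 3-methoxy group. This gives deoxybenzoin 13, where the route is rejoined.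

Step 3. The amine set free at work-up may add to the terminal ynone in conjugate fashion, the Grignard reagent may deprotonate the benzylic position of the amide instead of adding, and traces of base may isomerise or polymerise the ynone. The fallback releases the amine before the ynone exists and forms the ynone by a buffered oxidation. It sets out from Weinreb amide 8, which is reduced with i-Bu2AlH in THF at −78 °C to (2,3,4-trimethoxyphenyl)acetaldehyde F2. Addition of ethynylmagnesium bromide 9 in THF at −78 °C should give racemic 1-(2,3,4-trimethoxyphenyl)but-3-yn-2-ol F3. Oxidation with Dess–Martin periodinane and NaHCO3 in CH2Cl2 at 0 °C returns to ynone 11.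

Step 1. The crude lithium acylate carries lithium alkoxide and organolithium residues, so methyl transfer from the oxonium salt may be wasted on them. The electron-rich complex may also decompose during the aqueous work-up and on silica. The fallback purifies the acylate as a salt and forms the O–methyl bond by acylation and alcoholysis instead of direct alkylation. It sets out from acylate 4, which is precipitated from water with Me4NBr as tetramethylammonium pentacarbonyl(2-methoxyacryloyl)chromate F4, a solid that can be washed and dried. Acetyl bromide in CH2Cl2 at −40 °C should convert it into pentacarbonyl[acetoxy(1-methoxyethenyl)carbene]chromium F5. Methanol at −40 to 0 °C then displaces acetate and returns to carbene complex 5.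

**Further compounds**

F1 | step 4 | 3,4-dimethoxyphenyl (2,3,4-trimethoxyphenyl)acetate | COc1ccc(OC(=O)Cc2ccc(OC)c(OC)c2OC)cc1OC
F2 | step 3 | (2,3,4-trimethoxyphenyl)acetaldehyde | COc1ccc(CC=O)c(OC)c1OC
F3 | step 3 | 1-(2,3,4-trimethoxyphenyl)but-3-yn-2-ol (racemic) | C#CC(O)Cc1ccc(OC)c(OC)c1OC
F4 | step 1 | tetramethylammonium pentacarbonyl(2-methoxyacryloyl)chromate | COC(=C)C([O-])=[Cr](=C=O)(=C=O)(=C=O)(=C=O)=C=O.C[N+](C)(C)C
F5 | step 1 | pentacarbonyl[acetoxy(1-methoxyethenyl)carbene]chromium | COC(=C)C(OC(C)=O)=[Cr](=C=O)(=C=O)(=C=O)(=C=O)=C=O
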